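The ratio of product made to reagent charged is what I read first, since the reagent charge stood at 58.0 mM in old and new flasks alike and each step making product spends one reagent.

| flask | solid substrate | reagent | remark | time |
|---|---|---|---|---|
| maple | 29 mM | 58 mM | run made earlier |  |
| elm | 85 mM | 58 mM | run made earlier |  |
| larch | 300 mM | 58 mM | run made earlier |  |
| south-west | 30 mM | 58.0 mM |  | 20 h |
| north-east | 60 mM | 58.0 mM |  | 20 h |
| west | 120 mM | 58.0 mM |  | 20 h |
| north | 250 mM | 58.0 mM |  | 20 h |

| maple: time / h | maple: product / % | elm: time / h | elm: product / % | larch: time / h | larch: product / % |
|---|---|---|---|---|---|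
| 1.50 | 1.0 | 4.00 | 0.1 | 2.00 | 0.8 |
| 3.00 | 0.8 | 8.00 | 2.5 | 5.00 | 0.7 |
| 6.00 | 4.2 | 12.0 | 6.4 | 10.0 | 0.9 |
| 10.0 | 10.8 | 15.0 | 8.3 | 15.0 | 2.7 |
| 20.0 | 51.2 | 20.0 | 16.6 | 20.0 | 6.4 |

(each reading ± 1 percentage point)

- solid substrate is a solid; its amount is given per volume of the solution
- steps under discussion: solid substrate <-> starting material; starting material + reagent -> product + by-product; starting material + reagent + by-product -> product + 2 by-product
- at the start none of the solid substrate is in solution
- "hardly changes" means that all values lie within two and a half points (for a concentration: within two and a half percent of the largest)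

- [product] at the end for south-west, north-east, west, north, in this order
- the shape of the row from first to last (rises all the way / falls all the way / hardly changes / rises, then falls / falls, then rises)

1. Maple gave 0.256 of its reagent charge as product at 20.0 h. This fraction is the reagent share, the conversion of the reagent.

2. As zero of the scale I set the case where the solid charge makes no difference: one share across these charges. Elm read 0.243 and larch 0.331, though larch's 6.4% of its solid was far below maple's 51.2%.

3. From above, south-west can give no more than its solid charge, a share of 0.517. To tighten this, I noted that the asked charges lie inside those already read. One scatter is worth 0.00500 of share in maple but 0.0517 in larch. So I took maple plus two scatters, 0.266, as the top, and kept larch, 1.45 of its scatters above maple, as a doubt.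

4. From below, elm minus two of its scatters gave 0.214. I committed to 12.4 mM to 15.4 mM of product, the same along the row.

5. The forecast gave 14.8 mM, 14.8 mM, 14.8 mM, 14.8 mM, shape hardly changes: a share of 0.255, inside my bracket. Its ground was that “the rate does not depend on how much solid is charged”.

6. The flasks gave 15.0 mM, 15.0 mM, 15.0 mM, 15.0 mM, shape hardly changes.

    solid substrate ⇌ starting material, rate k1*(cs1 - [starting material]) while solid is left; crystals form when [starting material] > cs1 (solubility = 16.0 mM, k = 0.00190 min⁻¹)
    starting material + reagent → product + by-product (k = 0.0100 L mol⁻¹ min⁻¹)
    starting material + reagent + by-product → product + 2 by-product (k = 5.10 L² mol⁻² min⁻¹)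

The south-west share was 0.259, inside the bracket. Maple's share, a reading with its scatter, carried over, gives south-west 49.5% of its solid charge against 49.9% found, and north 5.94% against 5.99%. In south-west, starting material was made 1.46 times as fast as it was used up at 8.64 h, each step taken net. At 20.0 h that ratio stood at 0.793, with 29.2% of the solid charge still undissolved.

(All runs come from a simulation with constants of no real substance, and the scatter is random.)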